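**Strategy.** The 4-hydroxy-2-pyranone (ring atoms O1', C2' to C6') is treated as the lactone of a 3,5-dioxo acid whose enol C5'=C6' is stored as an alkyne. One gold-catalysed 6-endo-dig closure of a tert-butyl 3-oxohex-4-ynoate forms the O1'–C6' bond and the whole heterocycle with loss of isobutene, in a base-free medium. In the precursor the 1,3-diketone/hemiketal of the chromanone is masked as a 7-benzyloxy-5-(3-methylbutyl)chromone whose C2 carries the CH2–C≡C–CO–CH2–CO2t-Bu chain. Afterwards hydroxide hydrates the chromone to the 2-hydroxychromanone, hydrogenolysis frees O7, and the labile C2 hemiketal is funnelled into the (R) form by crystallisation with a chiral amine.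

Key step: step 10

Assumption: the C2 hemiketal epimerises only through its open 1,3-diketone when acid or base is present, and holds its configuration in the crystal and during a brief cold work-up. Which antipode of the resolving amine gives the less soluble salt of the (2R) acid cannot be foreseen; that antipode is fixed in a first crystallisation and the route is written for it.

**Step 1**
Reactants: 1 1-bromo-3,5-dimethoxybenzene; 2 (3-methylbutyl)magnesium bromide
Product: 3 1,3-dimethoxy-5-(3-methylbutyl)benzene
Conditions: NiCl2(dppp) (1 mol %), THF, 0 °C → reflux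
Reagents that add atoms: none
Why: Kumada–Corriu coupling: zerovalent nickel formed in situ inserts into the aryl C–Br bond, the primary alkyl Grignard transmetallates, and the chelating diphosphine favours reductive elimination over β-hydride loss, so the unbranched attachment of the chain should result.

**Step 2**
Reactants: 3 1,3-dimethoxy-5-(3-methylbutyl)benzene
Product: 4 5-(3-methylbutyl)benzene-1,3-diol
Conditions: BBr3 (2.5 equiv), CH2Cl2, −78 → 20 °C; then H2O
Reagents that add atoms: none
Why: Lewis-acid ether cleavage: BBr3 binds each methoxy oxygen and bromide removes the methyl group by SN2, a standard demethylation that the alkylarene tolerates.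

**Step 3**
Reactants: 4 5-(3-methylbutyl)benzene-1,3-diol
Product: 5 1-[2,4-dihydroxy-6-(3-methylbutyl)phenyl]ethan-1-one
Conditions: AcOH, BF3·OEt2, 90 °C; then aq. NaOAc
Reagents that add atoms: acetic acid, CC(=O)O
Why: Friedel–Crafts (Nencki-type) C-acylation: resorcinols are attacked para to a hydroxyl, which here is the ring carbon next to the alkyl chain, and the chelated ortho-hydroxy ketone that forms is deactivated towards a second acylation.

**Step 4**
Reactants: 5 1-[2,4-dihydroxy-6-(3-methylbutyl)phenyl]ethan-1-one
Product: 6 1-[4-(benzyloxy)-2-hydroxy-6-(3-methylbutyl)phenyl]ethan-1-one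
Conditions: BnBr (1.05 equiv), K2CO3, acetone, 50 °C
Reagents that add atoms: benzyl bromide, BrCc1ccccc1
Why: Williamson etherification: the 2-hydroxyl is held in a hydrogen bond to the acetyl carbonyl and is less nucleophilic, so one equivalent of benzyl bromide with a weak base should alkylate only the 4-hydroxyl.

**Step 5**
Reactants: 6 1-[4-(benzyloxy)-2-hydroxy-6-(3-methylbutyl)phenyl]ethan-1-one; 7 2-chloro-N-methoxy-N-methylacetamide
Product: 9 7-(benzyloxy)-2-(chloromethyl)-5-(3-methylbutyl)-4H-chromen-4-one, via 4-chloro-1,3-diketone 8 (not isolated)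
Conditions: LiN(SiMe3)2 (2.2 equiv), THF, −78 °C; 7, −78 → 0 °C; aq. HCl; then TsOH·H2O (cat.), toluene, 80 °C
Reagents that add atoms: none
Why: Claisen-type C-acylation of the ketone dianion by a Weinreb amide, whose chelated tetrahedral adduct holds the chloromethyl ketone back until the acidic quench (so no basic enolate can O-alkylate onto the CH2Cl), followed by acid-catalysed cyclodehydration of the 2-hydroxyaryl 1,3-diketone to the chromone.

**Step 6**
Reactants: 10 tert-butyl acetate; 11 3-(trimethylsilyl)prop-2-ynal
Product: 12 tert-butyl 3-hydroxy-5-(trimethylsilyl)pent-4-ynoate (racemic)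
Conditions: LiN(i-Pr)2 (1.05 equiv), THF, −78 °C; then 11; aq. NH4Cl
Reagents that add atoms: none
Why: Aldol addition of the lithiated ester to the ynal carbonyl (1,2-addition), giving a racemic carbinol whose configuration does not matter because it is oxidised in step 9.

**Step 7**
Reactants: 12 tert-butyl 3-hydroxy-5-(trimethylsilyl)pent-4-ynoate
Product: 13 tert-butyl 3-hydroxypent-4-ynoate (racemic)
Conditions: K2CO3 (0.2 equiv), MeOH, 0 °C
Reagents that add atoms: none
Why: Base-catalysed protodesilylation of the alkynylsilane by methoxide at silicon, which leaves the tert-butyl ester and the secondary alcohol untouched.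

**Step 8**
Reactants: 9 7-(benzyloxy)-2-(chloromethyl)-5-(3-methylbutyl)-4H-chromen-4-one; 13 tert-butyl 3-hydroxypent-4-ynoate
Product: 14 tert-butyl 6-[7-(benzyloxy)-5-(3-methylbutyl)-4-oxo-4H-chromen-2-yl]-3-hydroxyhex-4-ynoate (racemic)
Conditions: CuI (10 mol %), NaI (20 mol %), K2CO3 (1.5 equiv), DMF, 20 °C
Reagents that add atoms: none
Why: Copper-catalysed alkynylation of an activated allylic-type chloride (Jeffery-type coupling): the copper acetylide formed with carbonate displaces the halide with iodide as nucleophilic co-catalyst, and keeping the chain at the alcohol oxidation level leaves the new C6 methylene only weakly acidic.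

**Step 9**
Reactants: 14 tert-butyl 6-[7-(benzyloxy)-5-(3-methylbutyl)-4-oxo-4H-chromen-2-yl]-3-hydroxyhex-4-ynoate
Product: 15 tert-butyl 6-[7-(benzyloxy)-5-(3-methylbutyl)-4-oxo-4H-chromen-2-yl]-3-oxohex-4-ynoate
Conditions: Dess–Martin periodinane (1.15 equiv), NaHCO3, CH2Cl2, 0 °C; short silica plug, used at once
Reagents that add atoms: none
Why: Dess–Martin oxidation of the propargylic alcohol to the ynone under buffered, non-basic conditions, chosen so that the doubly activated C6 methylene of the skipped ynone is not deprotonated before the next step.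

**Step 10**
Reactants: 15 tert-butyl 6-[7-(benzyloxy)-5-(3-methylbutyl)-4-oxo-4H-chromen-2-yl]-3-oxohex-4-ynoate
Product: 16 7-(benzyloxy)-2-[(4-hydroxy-2-oxo-2H-pyran-6-yl)methyl]-5-(3-methylbutyl)-4H-chromen-4-one
Conditions: (SPhos)AuNTf2 (2 mol %), MeNO2/AcOH 4:1, 20 °C
Reagents that add atoms: none
Why: Cationic monovalent gold binds the C4≡C5 triple bond of 15, the carbonyl oxygen of the tert-butyl ester adds anti to C5, and the resulting oxocarbenium ion sheds its tert-butyl group as isobutene; protodeauration of the vinylgold species and enolisation of the C3 ketone then give the 4-hydroxy-2-pyranone. The closest known reaction type is the gold-catalysed cycloisomerisation of tert-butyl 3-oxoalk-4-ynoates to 4-hydroxy-2-pyranones. The single ring is closed in the 6-endo-dig mode (O1'–C6' bond) and no stereocentre is created. The step needs 6-endo rather than 5-exo attack, and cyclisation ahead of prototropic drift of the skipped ynone to an allenone. The first is secured by the ynone polarisation, which makes C5 the electrophilic carbon and leaves the ester oxygen as the only nucleophile able to reach it; the second by the base-free, weakly acidic medium and by using 15 directly after its oxidation. The chromone and the benzyl ether are inert to the carbophilic catalyst.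

**Step 11**
Reactants: 16 7-(benzyloxy)-2-[(4-hydroxy-2-oxo-2H-pyran-6-yl)methyl]-5-(3-methylbutyl)-4H-chromen-4-one
Product: 18 racemic 7-(benzyloxy)-2-hydroxy-2-[(4-hydroxy-2-oxo-2H-pyran-6-yl)methyl]-5-(3-methylbutyl)chroman-4-one, via ring-opened 1,3-diketone 17 (not isolated)
Conditions: NaOH (0.5 M aq., 5 equiv), THF, 0 → 20 °C; then 1 M HCl to pH 4, 0 °C
Reagents that add atoms: water (delivered as hydroxide), O
Why: Base-mediated chromone ring opening (oxa-Michael addition of hydroxide at C2, then retro-oxa-Michael) gives the phenoxide/diketone enolate, which as an anion resists retro-Claisen cleavage, and cold acidification lets the phenol add back to the C2 ketone to give the hemiketal, racemic because the diketone is achiral.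

**Step 12**
Reactants: 18 racemic 7-(benzyloxy)-2-hydroxy-2-[(4-hydroxy-2-oxo-2H-pyran-6-yl)methyl]-5-(3-methylbutyl)chroman-4-one
Product: 19 racemic 2,7-dihydroxy-2-[(4-hydroxy-2-oxo-2H-pyran-6-yl)methyl]-5-(3-methylbutyl)chroman-4-one
Conditions: H2 (1 atm), Pd/C (10 %), EtOAc, 20 °C, stopped at full conversion
Reagents that add atoms: none
Why: Catalytic hydrogenolysis of the aryl benzyl ether, which at one atmosphere and ambient temperature should be much faster than hydrogenation of the pyranone ring or the aryl ketone, while the hemiketal is untouched under these neutral conditions.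

**Step 13**
Reactants: 19 racemic 2,7-dihydroxy-2-[(4-hydroxy-2-oxo-2H-pyran-6-yl)methyl]-5-(3-methylbutyl)chroman-4-one; 20 enantiopure N,N-dimethyl-1-phenylethylamine, of the sense that deposits the (2R) salt
Product: 21 N,N-dimethyl-1-phenylethylammonium 6-{[(2R)-2,7-dihydroxy-5-(3-methylbutyl)-4-oxochroman-2-yl]methyl}-2-oxo-2H-pyran-4-olate
Conditions: 20 (1.05 equiv), EtOAc/MeCN, 45 → 5 °C, slurry aged with slow cooling; filtered
Reagents that add atoms: none
Why: Proposed new method: the pyranone OH (pKa about 5) forms an ammonium salt with the tertiary amine, the two C2 epimers of this salt are diastereomers that interconvert in solution through amine-catalysed ring opening to the achiral 1,3-diketone and re-closure, and the less soluble (2R) salt is drained from this equilibrium as it crystallises, so the C2 configuration is set by lattice (thermodynamic) control; the closest known reaction type is crystallisation-induced diastereomer transformation of configurationally labile lactols and of acids resolved as chiral ammonium salts, which has not been shown on a 2-hydroxychromanone hemiketal, and a tertiary amine is chosen because it cannot condense with the open diketone.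

**Step 14**
Reactants: 21 N,N-dimethyl-1-phenylethylammonium salt of the (2R) acid
Product: 22 (2R)-2,7-dihydroxy-2-[(4-hydroxy-2-oxo-2H-pyran-6-yl)methyl]-5-(3-methylbutyl)chroman-4-one
Conditions: 5 % aq. citric acid, EtOAc, 0 °C; concentrated below 20 °C; crystallised from EtOAc/heptane
Reagents that add atoms: none
Why: Acid–base salt breaking: the weak acid protonates the pyranolate and carries the amine into water, and the short, cold, weakly acidic contact avoids both acid-catalysed dehydration to the chromone and base-catalysed ring opening, so the configuration fixed in the crystal should be retained.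

**Compound list**
1 | 1-bromo-3,5-dimethoxybenzene | COc1cc(Br)cc(OC)c1 | starting material
2 | (3-methylbutyl)magnesium bromide | CC(C)CC[Mg]Br | starting material
3 | 1,3-dimethoxy-5-(3-methylbutyl)benzene | COc1cc(CCC(C)C)cc(OC)c1 | intermediate
4 | 5-(3-methylbutyl)benzene-1,3-diol | CC(C)CCc1cc(O)cc(O)c1 | intermediate
5 | 1-[2,4-dihydroxy-6-(3-methylbutyl)phenyl]ethan-1-one | CC(C)CCc1cc(O)cc(O)c1C(C)=O | intermediate
6 | 1-[4-(benzyloxy)-2-hydroxy-6-(3-methylbutyl)phenyl]ethan-1-one | CC(C)CCc1cc(OCc2ccccc2)cc(O)c1C(C)=O | intermediate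
7 | 2-chloro-N-methoxy-N-methylacetamide | CON(C)C(=O)CCl | starting material
8 | 1-[4-(benzyloxy)-2-hydroxy-6-(3-methylbutyl)phenyl]-4-chlorobutane-1,3-dione (not isolated) | CC(C)CCc1cc(OCc2ccccc2)cc(O)c1C(=O)CC(=O)CCl | intermediate
9 | 7-(benzyloxy)-2-(chloromethyl)-5-(3-methylbutyl)-4H-chromen-4-one | CC(C)CCc1cc(OCc2ccccc2)cc2oc(CCl)cc(=O)c12 | intermediate
10 | tert-butyl acetate | CC(=O)OC(C)(C)C | starting material
11 | 3-(trimethylsilyl)prop-2-ynal | C[Si](C)(C)C#CC=O | starting material
12 | tert-butyl 3-hydroxy-5-(trimethylsilyl)pent-4-ynoate (racemic) | CC(C)(C)OC(=O)CC(O)C#C[Si](C)(C)C | intermediate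
13 | tert-butyl 3-hydroxypent-4-ynoate (racemic) | CC(C)(C)OC(=O)CC(O)C#C | intermediate
14 | tert-butyl 6-[7-(benzyloxy)-5-(3-methylbutyl)-4-oxo-4H-chromen-2-yl]-3-hydroxyhex-4-ynoate (racemic) | CC(C)CCc1cc(OCc2ccccc2)cc2oc(CC#CC(O)CC(=O)OC(C)(C)C)cc(=O)c12 | intermediate
15 | tert-butyl 6-[7-(benzyloxy)-5-(3-methylbutyl)-4-oxo-4H-chromen-2-yl]-3-oxohex-4-ynoate | CC(C)CCc1cc(OCc2ccccc2)cc2oc(CC#CC(=O)CC(=O)OC(C)(C)C)cc(=O)c12 | intermediate
16 | 7-(benzyloxy)-2-[(4-hydroxy-2-oxo-2H-pyran-6-yl)methyl]-5-(3-methylbutyl)-4H-chromen-4-one | CC(C)CCc1cc(OCc2ccccc2)cc2oc(Cc3cc(O)cc(=O)o3)cc(=O)c12 | intermediate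
17 | 1-[4-(benzyloxy)-2-hydroxy-6-(3-methylbutyl)phenyl]-4-(4-hydroxy-2-oxo-2H-pyran-6-yl)butane-1,3-dione (not isolated) | CC(C)CCc1cc(OCc2ccccc2)cc(O)c1C(=O)CC(=O)Cc1cc(O)cc(=O)o1 | intermediate
18 | racemic 7-(benzyloxy)-2-hydroxy-2-[(4-hydroxy-2-oxo-2H-pyran-6-yl)methyl]-5-(3-methylbutyl)chroman-4-one | CC(C)CCc1cc(OCc2ccccc2)cc2c1C(=O)CC(O)(Cc1cc(O)cc(=O)o1)O2 | intermediate
19 | racemic 2,7-dihydroxy-2-[(4-hydroxy-2-oxo-2H-pyran-6-yl)methyl]-5-(3-methylbutyl)chroman-4-one | CC(C)CCc1cc(O)cc2c1C(=O)CC(O)(Cc1cc(O)cc(=O)o1)O2 | intermediate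
20 | N,N-dimethyl-1-phenylethylamine (enantiopure; hand of the amine not drawn here or in 21) | CC(N(C)C)c1ccccc1 | starting material
21 | N,N-dimethyl-1-phenylethylammonium 6-{[(2R)-2,7-dihydroxy-5-(3-methylbutyl)-4-oxochroman-2-yl]methyl}-2-oxo-2H-pyran-4-olate | CC(C)CCc1cc(O)cc2c1C(=O)C[C@@](O)(Cc1cc([O-])cc(=O)o1)O2.CC([NH+](C)C)c1ccccc1 | intermediate
22 | (2R)-2,7-dihydroxy-2-[(4-hydroxy-2-oxo-2H-pyran-6-yl)methyl]-5-(3-methylbutyl)chroman-4-one | CC(C)CCc1cc(O)cc2c1C(=O)C[C@@](O)(Cc1cc(O)cc(=O)o1)O2 | target

**Step count.** Total: 14 steps. Longest linear sequence: 12 steps (steps 1–5 and 8–14); steps 6 and 7 form the side branch.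

**Steps most likely to fail**

1. Step 13 (Proposed new method). The two diastereomeric salts may co-crystallise or not crystallise at all, or the hemiketal may re-equilibrate through ring opening while the acid is released in step 14. The fallback uses known chemistry and sets out from racemic 19. The enantiomers are separated by preparative chromatography on an amylose tris(3,5-dimethylphenylcarbamate) stationary phase (supercritical CO2/MeOH with 0.1 % formic acid, cooled column, fractions collected cold). The (2R) fraction is concentrated below 20 °C and gives 22 directly, so the route is rejoined at 22 and 21 is bypassed. The (2S) fraction is re-equilibrated with a trace of Et3N and injected again. This detour makes no new compound (F0).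

2. Step 10. The skipped ynone may isomerise by proton shift at C6 to the conjugated allenone, or oligomerise, before the ester oxygen closes. The fallback brings the pyranone in as an intact ring, sets out from 6 and rejoins at 16:
   - CS2 and KOt-Bu in THF, then acidification, should give 7-(benzyloxy)-4-hydroxy-5-(3-methylbutyl)-2H-chromene-2-thione F1.
   - S-Methylation (MeI, K2CO3, acetone) should give 7-(benzyloxy)-5-(3-methylbutyl)-2-(methylsulfanyl)-4H-chromen-4-one F2.
   - Oxidation with mCPBA in CH2Cl2 should give 7-(benzyloxy)-2-(methanesulfonyl)-5-(3-methylbutyl)-4H-chromen-4-one F3.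
   - The C6-methyl dianion of commercial 4-hydroxy-6-methyl-2H-pyran-2-one (LiN(i-Pr)2, 2.2 equiv, THF, −78 °C) should then displace methanesulfinate from C2 of F3 by addition–elimination and deliver 16.

3. Step 11. Hydroxide may add to C2 too slowly, or go on to retro-Claisen cleavage of the opened diketone or to opening of the pyranone lactone. The fallback opens the chromone with an amine instead, sets out from 16 and rejoins at 18. Pyrrolidine in EtOH at 40 °C should add at C2 and open the ring to the enaminone (2E)-1-[4-(benzyloxy)-2-hydroxy-6-(3-methylbutyl)phenyl]-4-(4-hydroxy-2-oxo-2H-pyran-6-yl)-3-(pyrrolidin-1-yl)but-2-en-1-one F4. Hydrolysis of F4 in THF/aqueous AcOH (pH about 4, 20 °C) should release the diketone, which closes to 18.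

**Further compounds**
F0 | step 13 | none | none
F1 | step 10 | 7-(benzyloxy)-4-hydroxy-5-(3-methylbutyl)-2H-chromene-2-thione | CC(C)CCc1cc(OCc2ccccc2)cc2oc(=S)cc(O)c12
F2 | step 10 | 7-(benzyloxy)-5-(3-methylbutyl)-2-(methylsulfanyl)-4H-chromen-4-one | CC(C)CCc1cc(OCc2ccccc2)cc2oc(SC)cc(=O)c12
F3 | step 10 | 7-(benzyloxy)-2-(methanesulfonyl)-5-(3-methylbutyl)-4H-chromen-4-one | CC(C)CCc1cc(OCc2ccccc2)cc2oc(S(C)(=O)=O)cc(=O)c12
F4 | step 11 | (2E)-1-[4-(benzyloxy)-2-hydroxy-6-(3-methylbutyl)phenyl]-4-(4-hydroxy-2-oxo-2H-pyran-6-yl)-3-(pyrrolidin-1-yl)but-2-en-1-one | CC(C)CCc1cc(OCc2ccccc2)cc(O)c1C(=O)/C=C(\Cc1cc(O)cc(=O)o1)N1CCCC1
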